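Everything rests on cutting the C19–C20 bond of the bicyclo[2.2.1]heptane. Because carbonyl carbon C20 is flanked by bridgehead C6 and by C19, whose neighbour C18 is the second fusion carbon of rings A and B, an acyl radical on C20 can add across a C18=C19 alkene of ring B: one thiol-catalysed chain step closes ring D, makes C19–C20 and creates C19 and C18. The precursor is a spiro aldehyde, a 13β-bromo octalin (rings A and B, C18=C19, free C16 carbinol) whose C8 carries a cyclopentane with cis isopropyl (C4) and formyl (C6) groups; it is built from (S)-Wieland–Miescher ketone. Borohydride reduction of the ketone ends the synthesis.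

Key step: step 19

Remark on the chemistry: locants C1–C20 follow the atom order of the target SMILES (C12 is the angular methyl, C17 the carbinol methyl); β is the face of rings A and B that carries C12, α the opposite face; the E and Z isomers of 9 are carried on together because both give 13.

Step 1
Reactants: 1 (S)-Wieland–Miescher ketone
Product: 2 (4aS,5S)-5-hydroxy-4a-methyl-4,4a,5,6,7,8-hexahydronaphthalen-2(3H)-one
Conditions: NaBH4 (0.3 equiv), EtOH, −10 °C
Reagents that add atoms: none
Why: Chemoselective sodium borohydride reduction touches only the saturated C13 ketone and delivers hydride on the α face, away from the axial C12 methyl, so the equatorial 13β alcohol should result.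

Step 2
Reactants: 2 (4aS,5S)-5-hydroxy-4a-methyl-4,4a,5,6,7,8-hexahydronaphthalen-2(3H)-one, 3 4-nitrobenzoic acid
Product: 4 (1R,8aS)-8a-methyl-6-oxo-1,2,3,4,6,7,8,8a-octahydronaphthalen-1-yl 4-nitrobenzoate
Conditions: PPh3, DIAD, THF, 0 → 25 °C
Reagents that add atoms: 4-nitrobenzoic acid 3, OC(=O)c1ccc(cc1)[N+](=O)[O-]
Why: Mitsunobu esterification should invert C13 by SN2 attack of the carboxylate anti to the equatorial oxyphosphonium group, a path that runs over the sp2 carbon C18 and is not blocked by the C12 methyl, giving the axial 13α ester.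

Step 3
Reactants: 4 (1R,8aS)-8a-methyl-6-oxo-1,2,3,4,6,7,8,8a-octahydronaphthalen-1-yl 4-nitrobenzoate
Product: 5 (4aS,5R)-5-hydroxy-4a-methyl-4,4a,5,6,7,8-hexahydronaphthalen-2(3H)-one
Conditions: K2CO3 (cat.), MeOH, 25 °C
Reagents that add atoms: none
Why: Base-catalysed transesterification breaks the acyl–oxygen bond only, so the inverted 13α configuration is kept and the enone is untouched.

Step 4
Reactants: 5 (4aS,5R)-5-hydroxy-4a-methyl-4,4a,5,6,7,8-hexahydronaphthalen-2(3H)-one, 6 tetrabromomethane
Product: 7 (4aS,5S)-5-bromo-4a-methyl-4,4a,5,6,7,8-hexahydronaphthalen-2(3H)-one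
Conditions: CBr4, PPh3, CH2Cl2, 0 → 40 °C
Reagents that add atoms: tetrabromomethane 6, BrC(Br)(Br)Br
Why: Appel bromination of the axial neopentylic alcohol should displace the oxyphosphonium group by SN2 with inversion to the equatorial 13β bromide, the electron-poor enone disfavouring the competing ionisation with C12 methyl shift, while elimination to the C13–C14 alkene is the expected by-product.

Step 5
Reactants: 7 (4aS,5S)-5-bromo-4a-methyl-4,4a,5,6,7,8-hexahydronaphthalen-2(3H)-one, 8 triethyl phosphonoacetate
Product: 9 ethyl (2E)-[(4aS,5S)-5-bromo-4a-methyl-4,4a,5,6,7,8-hexahydronaphthalen-2(3H)-ylidene]acetate (with its Z isomer)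
Conditions: NaH, THF, 0 → 65 °C
Reagents that add atoms: triethyl phosphonoacetate 8, CCOC(=O)CP(=O)(OCC)OCC
Why: Horner–Wadsworth–Emmons olefination at C8, the only ketone left, should give the dienoate, and the equatorial neopentylic bromide has no antiperiplanar hydrogen and should survive the base.

Step 6
Reactants: 9 ethyl (2E)-[(4aS,5S)-5-bromo-4a-methyl-4,4a,5,6,7,8-hexahydronaphthalen-2(3H)-ylidene]acetate
Product: 10 (2E)-2-[(4aS,5S)-5-bromo-4a-methyl-4,4a,5,6,7,8-hexahydronaphthalen-2(3H)-ylidene]ethan-1-ol
Conditions: DIBAL-H, CH2Cl2, −78 °C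
Reagents that add atoms: none
Why: DIBAL-H reduces the conjugated ester in 1,2 fashion to the primary allylic alcohol without touching the secondary alkyl bromide.

Step 7
Reactants: 10 (2E)-2-[(4aS,5S)-5-bromo-4a-methyl-4,4a,5,6,7,8-hexahydronaphthalen-2(3H)-ylidene]ethan-1-ol, 11 triethyl orthoacetate
Product: 13 ethyl 2-[(2S,4aS,5S)-5-bromo-2-ethenyl-4a-methyl-2,3,4,4a,5,6,7,8-octahydronaphthalen-2-yl]acetate, via mixed ketene acetal 12 (not isolated)
Conditions: MeC(OEt)3 (neat), EtCO2H (cat.), 140 °C, EtOH distilled off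
Reagents that add atoms: triethyl orthoacetate 11, CCOC(C)(OCC)OCC
Why: In this Johnson–Claisen rearrangement the ketene acetal undergoes a chair [3,3] shift that forms the C7–C8 bond and leaves a vinyl group (C4=C5) on C8 with C18=C19 in place; bond formation is expected on the α face of the half-chair ring B, the axial direction anti to the C12 methyl that reagents also take at C3 of steroidal 4-en-3-ones, which sets the C8 quaternary centre with C7 α and C4 β.

Step 8
Reactants: 13 ethyl 2-[(2S,4aS,5S)-5-bromo-2-ethenyl-4a-methyl-2,3,4,4a,5,6,7,8-octahydronaphthalen-2-yl]acetate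
Product: 14 ethyl 2-[(2S,4aS,5S,8R)-5-bromo-2-ethenyl-8-hydroxy-4a-methyl-2,3,4,4a,5,6,7,8-octahydronaphthalen-2-yl]acetate
Conditions: SeO2 (0.5 equiv), t-BuOOH, CH2Cl2, 25 °C
Reagents that add atoms: tert-butyl hydroperoxide, CC(C)(C)OO; selenium dioxide (oxygen carrier), O=[Se]=O
Why: Selenium dioxide allylic oxidation (ene reaction then [2,3] shift) keeps the double bond at C18=C19 and hydroxylates C16, the only allylic C–H position because C8 and C11 are quaternary and the vinyl group has no allylic hydrogen; the 16β alcohol is expected, but either epimer serves.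

Step 9
Reactants: 14 ethyl 2-[(2S,4aS,5S,8R)-5-bromo-2-ethenyl-8-hydroxy-4a-methyl-2,3,4,4a,5,6,7,8-octahydronaphthalen-2-yl]acetate
Product: 15 ethyl 2-[(2S,4aS,5S)-5-bromo-2-ethenyl-4a-methyl-8-oxo-2,3,4,4a,5,6,7,8-octahydronaphthalen-2-yl]acetate
Conditions: Dess–Martin periodinane, CH2Cl2, 25 °C
Reagents that add atoms: none
Why: Dess–Martin oxidation of the secondary allylic alcohol gives the C16 enone, leaves alkenes, ester and bromide alone, and removes the C16 stereocentre.

Step 10
Reactants: 15 ethyl 2-[(2S,4aS,5S)-5-bromo-2-ethenyl-4a-methyl-8-oxo-2,3,4,4a,5,6,7,8-octahydronaphthalen-2-yl]acetate, 16 methylmagnesium bromide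
Product: 17 ethyl 2-[(2S,4aS,5S,8R)-5-bromo-2-ethenyl-8-hydroxy-4a,8-dimethyl-2,3,4,4a,5,6,7,8-octahydronaphthalen-2-yl]acetate
Conditions: MeMgBr, LaCl3·2LiCl (0.3 equiv), THF, −78 °C
Reagents that add atoms: methylmagnesium bromide 16, C[Mg]Br
Why: Lanthanide-promoted Grignard 1,2-addition to the enone carbonyl is much faster than attack on the ester at low temperature and should occur on the α face, since the β face of C16 is shielded by the 1,3-related axial C12 methyl, giving the axial 16β alcohol with the C17 methyl α as in the target.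

Step 11
Reactants: 17 ethyl 2-[(2S,4aS,5S,8R)-5-bromo-2-ethenyl-8-hydroxy-4a,8-dimethyl-2,3,4,4a,5,6,7,8-octahydronaphthalen-2-yl]acetate, 18 N,O-dimethylhydroxylamine hydrochloride
Product: 19 2-[(2S,4aS,5S,8R)-5-bromo-2-ethenyl-8-hydroxy-4a,8-dimethyl-2,3,4,4a,5,6,7,8-octahydronaphthalen-2-yl]-N-methoxy-N-methylacetamide
Conditions: i-PrMgCl, THF, −20 → 0 °C
Reagents that add atoms: N,O-dimethylhydroxylamine hydrochloride 18, CNOC.Cl
Why: Weinreb amide formation by aminolysis of the ethyl ester with the magnesium amide of the hydroxylamine tolerates the alkyl bromide and the tertiary alkoxide formed by the excess base.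

Step 12
Reactants: 19 2-[(2S,4aS,5S,8R)-5-bromo-2-ethenyl-8-hydroxy-4a,8-dimethyl-2,3,4,4a,5,6,7,8-octahydronaphthalen-2-yl]-N-methoxy-N-methylacetamide, 20 vinylmagnesium bromide
Product: 21 1-[(2S,4aS,5S,8R)-5-bromo-2-ethenyl-8-hydroxy-4a,8-dimethyl-2,3,4,4a,5,6,7,8-octahydronaphthalen-2-yl]but-3-en-2-one
Conditions: CH2=CHMgBr, THF, −20 → 0 °C; cold aq. NH4Cl
Reagents that add atoms: vinylmagnesium bromide 20, C=C[Mg]Br
Why: Grignard addition to the Weinreb amide stops at the chelated tetrahedral adduct, so work-up should release the vinyl ketone without over-addition, one further equivalent being used up by the tertiary alcohol.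

Step 13
Reactants: 21 1-[(2S,4aS,5S,8R)-5-bromo-2-ethenyl-8-hydroxy-4a,8-dimethyl-2,3,4,4a,5,6,7,8-octahydronaphthalen-2-yl]but-3-en-2-one
Product: 22 spiro enone (ring C as cyclopent-2-en-1-one with C6 carbonyl and C4=C5; C4 β and C7 α on C8)
Conditions: second-generation Grubbs catalyst RuCl2(=CHPh)(PCy3)(H2IMes) (5 mol%), CH2Cl2, 40 °C
Reagents that add atoms: none
Why: Ring-closing metathesis of the two monosubstituted alkenes closes ring C as a cyclopentenone with loss of ethene, the hindered trisubstituted C18=C19 alkene being inert to the catalyst.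

Step 14
Reactants: 22 spiro enone, 23 isopropenylboronic acid pinacol ester
Product: 24 4-isopropenyl spiro ketone (isopropenyl on C4 cis to C19)
Conditions: [RhCl(C2H4)2]2 (2.5 mol%), (S)-BINAP (6 mol%), KOH (0.5 equiv), dioxane/H2O (10:1), 50 °C
Reagents that add atoms: isopropenylboronic acid pinacol ester 23, CC(=C)B1OC(C)(C)C(C)(C)O1
Why: The rhodium-catalysed asymmetric 1,4-addition of the alkenylboronate (Hayashi–Miyaura reaction) sets C4 under ligand control, because (S)-BINAP directs alkenyl transfer to the 2-si face of cyclopent-2-enones, which in 22 is the ring C face syn to C19, and the weak intrinsic bias of the spiro enone should be overridden.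

Step 15
Reactants: 24 4-isopropenyl spiro ketone
Product: 25 4-isopropyl spiro ketone
Conditions: H2 (1 atm), RhCl(PPh3)3 (5 mol%), toluene, 25 °C
Reagents that add atoms: none
Why: Homogeneous hydrogenation with RhCl(PPh3)3 saturates the unhindered 1,1-disubstituted alkene and should leave the hindered C18=C19 bond, the ketone and the C–Br bond alone.

Step 16
Reactants: 25 4-isopropyl spiro ketone, 26 methyltriphenylphosphonium bromide
Product: 27 C6 methylene compound
Conditions: Ph3PCH3Br, KOt-Bu, THF, 0 → 25 °C
Reagents that add atoms: methyltriphenylphosphonium bromide 26, C[P+](c1ccccc1)(c1ccccc1)c1ccccc1.[Br-]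
Why: Wittig methylenation of the cyclopentanone brings in C20 as an exocyclic methylene, excess ylide making up for deprotonation of the tertiary alcohol.

Step 17
Reactants: 27 C6 methylene compound
Product: 29 C20 primary alcohol (hydroxymethyl on C6 cis to the isopropyl group and to C19), via B-alkyl-9-BBN adduct 28 (not isolated)
Conditions: 9-BBN, THF, 0 → 25 °C; then NaOH, H2O2, 0 °C
Reagents that add atoms: hydrogen peroxide, OO
Why: Hydroboration–oxidation with bulky 9-BBN should be selective for the 1,1-disubstituted alkene, put boron on terminal C20 and deliver hydrogen to C6 on the ring C face opposite the isopropyl group, so that the hydroxymethyl group ends cis to the isopropyl group and to C19.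

Step 18
Reactants: 29 C20 primary alcohol
Product: 30 spiro aldehyde (key-step precursor)
Conditions: Dess–Martin periodinane, pyridine, CH2Cl2, 0 °C
Reagents that add atoms: none
Why: Buffered Dess–Martin oxidation converts the primary alcohol into the aldehyde without epimerising C6, and the tertiary allylic alcohol cannot be oxidised.

Step 19
Reactants: 30 spiro aldehyde
Product: 31 C20 ketone (bicyclo[2.2.1]heptan-2-one, rings A to D complete)
Conditions: t-C12H25SH (0.3 equiv), AIBN (0.2 equiv in portions), PhCl (0.02 M), 80 °C, degassed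
Reagents that add atoms: none
Why: A thiyl radical from the thiol and the initiator abstracts the formyl hydrogen of 30, the nucleophilic C20 acyl radical adds to C19, and the tertiary C18 radical takes hydrogen back from the thiol, which regenerates the chain carrier. The closest known reaction type is the thiol-catalysed intramolecular radical hydroacylation of alkenals to cyclopentanones. Ring D (C6, C7, C8, C19, C20) closes in the 5-exo-trig mode, which completes the bicyclo[2.2.1]heptan-2-one, whereas 6-endo attack at the fully substituted C18 is disfavoured. C19 is fixed by the tether: C20 hangs from C6 on the ring C face syn to C19 and the axial C7 link lets it reach only the α face of C19, so ring D must be cis-fused to ring B. C18 is set in the hydrogen transfer, which should come from the α face because the β face is flanked by the axial C12 methyl and the axial C16 hydroxyl, giving the trans fusion of rings A and B. The step needs ring closure to outrun decarbonylation of the secondary acyl radical and needs the C13 bromide to survive: the spiro centre C8 holds C20 close to C19, reversible formyl hydrogen transfer keeps the acyl radical available, and thiyl, acyl and alkyl radicals do not abstract bromine from a secondary alkyl bromide at a competitive rate.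

Step 20
Reactants: 31 C20 ketone
Product: 32 CNP0295684.1 (target, endo C20 alcohol)
Conditions: NaBH4, MeOH, −20 → 0 °C
Reagents that add atoms: none
Why: Sodium borohydride reduction of the norbornanone-type ketone should take place from the exo face, the side of the C7 methylene bridge, because the endo face is blocked by the endo hydrogen on C5 under the C4–C5 bridge, which gives the endo alcohol.

Compound list
1 | (S)-Wieland–Miescher ketone, (8aS)-8a-methyl-3,4,8,8a-tetrahydronaphthalene-1,6(2H,7H)-dione | O=C1CC[C@]2(C)C(=O)CCCC2=C1 | starting material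
2 | (4aS,5S)-5-hydroxy-4a-methyl-4,4a,5,6,7,8-hexahydronaphthalen-2(3H)-one (13β-OH, cis to C12) | O=C1CC[C@]2(C)[C@@H](O)CCCC2=C1 | intermediate
3 | 4-nitrobenzoic acid | OC(=O)c1ccc(cc1)[N+](=O)[O-] | starting material
4 | (1R,8aS)-8a-methyl-6-oxo-1,2,3,4,6,7,8,8a-octahydronaphthalen-1-yl 4-nitrobenzoate (13α ester) | O=C1CC[C@]2(C)[C@H](OC(=O)c3ccc(cc3)[N+](=O)[O-])CCCC2=C1 | intermediate
5 | (4aS,5R)-5-hydroxy-4a-methyl-4,4a,5,6,7,8-hexahydronaphthalen-2(3H)-one (13α-OH, axial) | O=C1CC[C@]2(C)[C@H](O)CCCC2=C1 | intermediate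
6 | tetrabromomethane | BrC(Br)(Br)Br | starting material
7 | (4aS,5S)-5-bromo-4a-methyl-4,4a,5,6,7,8-hexahydronaphthalen-2(3H)-one (13β-Br, equatorial) | O=C1CC[C@]2(C)[C@@H](Br)CCCC2=C1 | intermediate
8 | triethyl phosphonoacetate | CCOC(=O)CP(=O)(OCC)OCC | starting material
9 | ethyl (2E)-[(4aS,5S)-5-bromo-4a-methyl-4,4a,5,6,7,8-hexahydronaphthalen-2(3H)-ylidene]acetate (E isomer shown, Z isomer accompanies it) | CCOC(=O)/C=C1\CC[C@]2(C)[C@@H](Br)CCCC2=C1 | intermediate
10 | (2E)-2-[(4aS,5S)-5-bromo-4a-methyl-4,4a,5,6,7,8-hexahydronaphthalen-2(3H)-ylidene]ethan-1-ol | OC/C=C1\CC[C@]2(C)[C@@H](Br)CCCC2=C1 | intermediate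
11 | triethyl orthoacetate | CCOC(C)(OCC)OCC | starting material
12 | mixed ketene acetal of 10 (1-ethoxyvinyl ether) | C=C(OCC)OC/C=C1\CC[C@]2(C)[C@@H](Br)CCCC2=C1 | intermediate (not isolated)
13 | ethyl 2-[(2S,4aS,5S)-5-bromo-2-ethenyl-4a-methyl-2,3,4,4a,5,6,7,8-octahydronaphthalen-2-yl]acetate (acetate arm α, vinyl β on C8) | CCOC(=O)C[C@]1(C=C)CC[C@]2(C)[C@@H](Br)CCCC2=C1 | intermediate
14 | ethyl 2-[(2S,4aS,5S,8R)-5-bromo-2-ethenyl-8-hydroxy-4a-methyl-2,3,4,4a,5,6,7,8-octahydronaphthalen-2-yl]acetate (16β-OH) | CCOC(=O)C[C@]1(C=C)CC[C@]2(C)[C@@H](Br)CC[C@@H](O)C2=C1 | intermediate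
15 | ethyl 2-[(2S,4aS,5S)-5-bromo-2-ethenyl-4a-methyl-8-oxo-2,3,4,4a,5,6,7,8-octahydronaphthalen-2-yl]acetate | CCOC(=O)C[C@]1(C=C)CC[C@]2(C)[C@@H](Br)CCC(=O)C2=C1 | intermediate
16 | methylmagnesium bromide | C[Mg]Br | starting material
17 | ethyl 2-[(2S,4aS,5S,8R)-5-bromo-2-ethenyl-8-hydroxy-4a,8-dimethyl-2,3,4,4a,5,6,7,8-octahydronaphthalen-2-yl]acetate (16β-OH, C17 α) | CCOC(=O)C[C@]1(C=C)CC[C@]2(C)[C@@H](Br)CC[C@@](C)(O)C2=C1 | intermediate
18 | N,O-dimethylhydroxylamine hydrochloride | CNOC.Cl | starting material
19 | 2-[(2S,4aS,5S,8R)-5-bromo-2-ethenyl-8-hydroxy-4a,8-dimethyl-2,3,4,4a,5,6,7,8-octahydronaphthalen-2-yl]-N-methoxy-N-methylacetamide | CON(C)C(=O)C[C@]1(C=C)CC[C@]2(C)[C@@H](Br)CC[C@@](C)(O)C2=C1 | intermediate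
20 | vinylmagnesium bromide | C=C[Mg]Br | starting material
21 | 1-[(2S,4aS,5S,8R)-5-bromo-2-ethenyl-8-hydroxy-4a,8-dimethyl-2,3,4,4a,5,6,7,8-octahydronaphthalen-2-yl]but-3-en-2-one | C=CC(=O)C[C@]1(C=C)CC[C@]2(C)[C@@H](Br)CC[C@@](C)(O)C2=C1 | intermediate
22 | spiro enone: cyclopent-2-en-1-one (C6=O, C4=C5) spiro at C8 on the 13β-bromo-16β-hydroxy octalin; C4 β, C7 α | O=C1C=C[C@@]2(C1)CC[C@]3(C)[C@@H](Br)CC[C@@](C)(O)C3=C2 | intermediate
23 | isopropenylboronic acid pinacol ester | CC(=C)B1OC(C)(C)C(C)(C)O1 | starting material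
24 | 4-isopropenyl spiro ketone (isopropenyl on C4 cis to C19, C6 ketone) | CC(=C)[C@@H]1CC(=O)C[C@@]12CC[C@]3(C)[C@@H](Br)CC[C@@](C)(O)C3=C2 | intermediate
25 | 4-isopropyl spiro ketone | CC(C)[C@@H]1CC(=O)C[C@@]12CC[C@]3(C)[C@@H](Br)CC[C@@](C)(O)C3=C2 | intermediate
26 | methyltriphenylphosphonium bromide | C[P+](c1ccccc1)(c1ccccc1)c1ccccc1.[Br-] | starting material
27 | C6 methylene compound (exocyclic C6=C20) | CC(C)[C@@H]1CC(=C)C[C@@]12CC[C@]3(C)[C@@H](Br)CC[C@@](C)(O)C3=C2 | intermediate
28 | B-alkyl-9-BBN adduct (boron on C20) | CC(C)[C@@H]1C[C@H](CB2C3CCCC2CCC3)C[C@@]12CC[C@]3(C)[C@@H](Br)CC[C@@](C)(O)C3=C2 | intermediate (not isolated)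
29 | C20 primary alcohol (CH2OH on C6 cis to isopropyl and C19) | CC(C)[C@@H]1C[C@H](CO)C[C@@]12CC[C@]3(C)[C@@H](Br)CC[C@@](C)(O)C3=C2 | intermediate
30 | spiro aldehyde, key-step precursor (CHO on C6 cis to isopropyl and C19) | CC(C)[C@@H]1C[C@H](C=O)C[C@@]12CC[C@]3(C)[C@@H](Br)CC[C@@](C)(O)C3=C2 | intermediate
31 | C20 ketone, key-step product | CC(C)[C@@H]1C[C@H]2C[C@@]13CC[C@]1(C)[C@@H](Br)CC[C@@](C)(O)[C@H]1[C@@H]3C2=O | intermediate
32 | CNP0295684.1 (endo C20 alcohol) | CC(C)[C@@H]1C[C@H]2C[C@@]13CC[C@]1(C)[C@@H](Br)CC[C@@](C)(O)[C@H]1[C@@H]3[C@H]2O | target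

Total step count: 20. Longest linear sequence: 20 steps, from 1 to 32.

Steps most likely to fail

Step 19 (key step). The process at risk is loss of carbon monoxide from the C20 acyl radical, or simple return of hydrogen to it, ahead of a ring closure that builds norbornanone strain and a peri contact between C20 and the C17 methyl. A first remedy within the step is a lower temperature with a low-temperature azo initiator. The fallback changes the radical: starting from aldehyde 30, a ketyl–alkene reductive cyclisation (SmI2, HMPA, t-BuOH, THF, −78 °C, about two equivalents of SmI2 added to the aldehyde so that the neopentylic bromide is spared) forms the same C19–C20 bond through a C20 ketyl radical that cannot decarbonylate. It should give the ring D alcohol as 32 together with its C20 epimer, the exo alcohol F1; Dess–Martin oxidation of the mixture comes back to the route at ketone 31.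

Step 7. The process at risk is poor facial selectivity at C8, with the acetate arm entering on the β face and giving the C8 epimer of 13. The fallback sets out from bromo enone 7 and installs the two arms in the opposite order. Knoevenagel condensation with diethyl malonate (TiCl4, pyridine, THF) should give the alkylidene malonate F2. Copper-catalysed 1,4-addition of vinylmagnesium bromide (CuBr·SMe2, TMSCl, THF, −78 °C) then makes the vinyl group the incoming partner on the face that proved accessible, giving the vinyl malonate F3. Krapcho dealkoxycarbonylation (LiCl, wet DMSO, 150 °C) comes back to the route at ester 13.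

Step 14. The process at risk is stalled alkenyl transfer at the neopentylic C4, or eroded facial selectivity if catalyst and substrate are mismatched. The fallback sets out from spiro enone 22 and moves the stereo-determining event from C–C to C–H bond formation. Copper-catalysed conjugate addition of isopropylmagnesium chloride with TMSCl (CuBr·SMe2, HMPA, THF, −78 °C) should give the silyl enol ether F4 as a C4 epimer mixture. Saegusa–Ito oxidation (Pd(OAc)2, MeCN) then gives the 4-isopropyl enone F5, in which C4 is no longer a stereocentre. A ligand-controlled copper hydride conjugate reduction (Cu(OAc)2, the enantiomer of DTBM-SEGPHOS that delivers hydride to the face anti to C19, (EtO)2MeSiH, t-BuOH, toluene) comes back to the route at ketone 25.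

Further compounds
F1 | step 19 | exo C20 alcohol (C20 epimer of 32) | CC(C)[C@@H]1C[C@H]2C[C@@]13CC[C@]1(C)[C@@H](Br)CC[C@@](C)(O)[C@H]1[C@@H]3[C@@H]2O
F2 | step 7 | diethyl 2-[(4aS,5S)-5-bromo-4a-methyl-4,4a,5,6,7,8-hexahydronaphthalen-2(3H)-ylidene]malonate | CCOC(=O)C(C(=O)OCC)=C1CC[C@]2(C)[C@@H](Br)CCCC2=C1
F3 | step 7 | diethyl 2-[(4aS,5S)-5-bromo-2-ethenyl-4a-methyl-2,3,4,4a,5,6,7,8-octahydronaphthalen-2-yl]malonate (vinyl β on C8) | CCOC(=O)C(C(=O)OCC)[C@]1(C=C)CC[C@]2(C)[C@@H](Br)CCCC2=C1
F4 | step 14 | trimethylsilyl enol ether of the 4-isopropyl spiro ketone (C5=C6, C4 epimers) | CC(C)C1C=C(O[Si](C)(C)C)C[C@@]12CC[C@]3(C)[C@@H](Br)CC[C@@](C)(O)C3=C2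
F5 | step 14 | 4-isopropyl spiro enone (C4=C5, C6 ketone) | CC(C)C1=CC(=O)C[C@@]12CC[C@]3(C)[C@@H](Br)CC[C@@](C)(O)C3=C2
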